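Readings and results are calculated for substances that don't exist; noise was put on by code.

Which flask ends with more product once the feed is in, dawn or winter?

* which of the two ends with the higher amount of product, in percent of the starting material charged ("neither" if they lie within 2 percentage points) (dawn / winter / neither)
* product at the end, in percent of the starting material charged, dawn
* product at the end, in percent of the starting material charged, winter

| setting | maple | dawn | winter |
|---|---|---|---|
| starting material | 10 mM (fed, over 25 min) | 40 mM (fed, over 25 min) | 10 mM (fed, over 25 min) |
| coupling partner | 16 mM | 11.0 mM | 11.0 mM |
| free catalyst | 0.50 mM | 0.50 mM | 0.50 mM |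
| temperature | 10 °C |  |  |
| remark | run made earlier; the fed solution adds 0.20 times the starting volume | at 30 °C throughout; the fed solution adds 0.20 times the starting volume | at 10 °C until 8.0 min, from then on at 30 °C; the fed solution adds 0.20 times the starting volume |
| time |  | 25 min | 25 min |

maple run (percent of the starting material charged)

| time / min | product / % |
|---|---|
| 1.33 | 0 |
| 3.00 | 1.0 |
| 4.00 | 1.1 |
| 6.00 | 2.4 |
| 8.00 | 6.1 |

(scatter of a reading: 0.5 percentage points)

- amounts are per litre of the starting volume; all of the dose is in the solution fed
- the analysis behind the earlier runs scatters by 0.5 percentage points, standard deviation
- the earlier runs do not show what temperature does; that part of a forecast is a guess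
- percentages count the whole charge, also what has not yet gone in

**What can dawn hold at most?** If one product takes one starting material and one coupling partner, dawn gives 27.5 %, and this ratio of charges, c(coupling partner)/c(starting material), is the ceiling. The coupling partner is dawn's limiting reagent. In winter the same ratio is 110 %, so there the charge of starting material caps the yield at 100 %, and the ceiling does not bind.

**Does dawn reach its ceiling in time?** Count lifetimes. In maple, product reads as growing roughly with the square of time, as it does if the rate follows the accumulated feed, and I take the last reading, 6.1 % at 8.00 min, which stands further above the scatter than the earlier ones. It gives a lifetime of fed starting material of 21.0 min, as a reading. If the rate is first order in coupling partner, which maple cannot show, dawn's accumulating feed gives the partner 1.49 lifetimes even at the cold temperature. On this reckoning 22.6 % of it remains, and dawn is warmer, by a factor that is a guess. So I expect dawn just under its ceiling.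

**And winter, if it stayed cold?** At winter's lower partner charge I reckon the lifetime stretches to 30.5 min. A steady feed over 25 min then gives, by my estimate, 31.7 %, which is more than dawn's ceiling.

**Where is that weak?** The margin is 4.2 percentage points, and my estimate holds partner and volume constant, though both change in the flask. The warming of winter from 8.0 min is not in the estimate, and its factor is a guess. I commit to winter, counting on that warming, without a firm figure for it.

The forecast named winter, with 26 % for dawn and 50 % for winter, reasoning that in dawn “the 11 mM partner is nearly used up by 25 min”.

The flask gives winter: dawn 26.6 %, winter 62.9 %.

    catalyst intermediate B → spent catalyst (k = 0.00950 /min, Ea = 91.0 kJ/mol)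
    catalyst intermediate B → free catalyst + product (k = 9.20 /min, Ea = 79.0 kJ/mol)
    coupling partner + free catalyst → catalyst intermediate A (k = 130 /M/min, Ea = 52.0 kJ/mol)
    starting material + catalyst intermediate A ⇌ catalyst intermediate B (K = 150 /M, k = 120 /M/min, Ea = 56.0 kJ/mol, ΔH = −18.0 kJ/mol)
    2 starting material → homo dimer (k = 6.00 /M/min, Ea = 35.0 kJ/mol)
    (constants at 10 °C)

Dawn ended at 26.6 %, below its ceiling of 27.5 %, with 2.82 % of its coupling partner charge still free. Its high charge of starting material is the main reason for the low percentage: dawn run at winter's concentration of starting material gives 66.8 % instead of 26.6 %. A neighbour of dawn with 4.4 mM of coupling partner has a ceiling of 11.0 % and ends at 10.9 %.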